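The choice of which charge to feed slowly rests on one quantity: of the starting material leaving at a given moment, the part that leaves towards target.

    catalyst intermediate A → free catalyst + target (k1 = 34 /s)
    starting material + free catalyst ⇌ catalyst intermediate A (K2 = 2000 /M, k2 = 9000 /M/s)
    catalyst intermediate B → free catalyst + second product (k3 = 30 /s)
    free catalyst ⇌ dormant form (K4 = 3.0, k4 = 0.13 /s)
    starting material → uncatalysed product (k5 = 0.58 /s)
    second substrate + free catalyst ⇌ catalyst intermediate B (K6 = 1200 /M, k6 = 12000 /M/s)

| flask | starting material | second substrate | free catalyst | time | remark |
|---|---|---|---|---|---|
| south | 0.010 M | 10.0 mM (fed, over 8.0 s) | 60 µM | 12 s | all else is in the flask from the start; the feed brings no volume worth counting |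
| south-west | 0.010 M (fed, over 8.0 s) | 10.0 mM | 60 µM | 12 s | all else is in the flask from the start; the feed brings no volume worth counting |
| east | 0.010 M | 10.0 mM | 60 µM | 12 s | everything together at the start |
| south-east | 0.010 M | 10.0 mM (in portions, 2, over 8.0 s) | 60 µM | 12 s | first portion at the start, last at 8.0 s |

1. the flask with the highest amount of target, in percent of the starting material charged ("all alike" if they lie within 1.5 percentage points) (south / south-west / east / south-east / all alike)
2. final target, as a percentage of the starting material charged, in south
3. final target, as a percentage of the starting material charged, in south-west
4. final target, as a percentage of the starting material charged, in east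
5. final target, as a percentage of the starting material charged, in south-east

Catalyst intermediate A has a breakdown half-life of 0.020 s in east, far shorter than the 1.2 s of starting material by the uncatalysed step, so it can be held at steady state. Its forward breakdown at 34 /s is faster than its return at 4.50 /s, so capture by free catalyst counts with k_c = 7950 /M/s, and k_c times free catalyst is a pseudo-first-order constant. Catalyst intermediate B, with a half-life of 0.023 s, is treated alike. Each bound form is then a tie-up number times free catalyst: T_A = 2.34 for the charged starting material and T_B = 3.00 for the charged second substrate. The dormant form relaxes with a half-life of 4.00 s, longer than the 1.2 s of the uncatalysed step, so this reckoning leaves it out.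

For east, free catalyst is taken as the charge over one plus T_A plus T_B at the start, which gives a pseudo-first-order constant of 0.0752 /s and a share of 11.5% against the uncatalysed 0.58 /s. Setting T_A to zero and keeping T_B unchanged gives a constant of 0.119 /s and a share of 17.1%. The mean of these two ends, 14.3%, is the capture share φ, my figure for target in east. In south-east the last portion arrives after 6.69 half-lives of the uncatalysed step, so T_B is taken at 1.50 and φ becomes 19.6%. South starts without T_B at a share of 19.8%, against 11.5% at the start of east and 14.5% at the start of south-east, so south is my choice for highest. South-west, whose T_A changes with its feed, gets no figure.

The forecast named south, with 23% in south, 19% in south-west, 14.5% in east and 19.5% in south-east, holding that “the yield depends on how much catalyst is free for it in those first seconds”.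

The flasks gave 23.6% in south, 19.8% in south-west, 14.9% in east and 19.6% in south-east, so south stands highest.

Against these, φ reads 14.3% for east and 19.6% for south-east. The neighbouring flask repeats east with 3.6 × 10⁻⁵ M of free catalyst. The same reckoning gives 9.10%, which is 0.636 of the φ for east. That neighbouring flask ended with 9.16% target.

The constants are made up; the result is computed.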